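Whatever was charged stood at any moment as starting material, single product, double product or side product, and in the earlier runs double product could have come from single product. So in a stretch of a run, the gain in single plus double product is what the readings show of the product made from the starting material, side product not counted, and the gain in double product is what went on to the second step.

all flasks: gas 0.48 mM (held)

| flask | starting material | remark | time |
|---|---|---|---|
| zeta | 2.7 mM | run made earlier |  |
| eta | 8.9 mM | run made earlier |  |
| alpha | 31 mM | run made earlier |  |
| elm | 10 mM |  | 30 h |
| maple | 3.0 mM |  | 30 h |
| ash | 30 mM |  | 30 h |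
| oak | 6.0 mM |  | 30 h |

| run | time / h | single product / % | double product / % |
|---|---|---|---|
| zeta | 2.00 | 4.4 | 0 |
| zeta | 5.00 | 10.9 | 2.3 |
| zeta | 10.0 | 19.4 | 9.1 |
| zeta | 15.0 | 20.3 | 18.7 |
| zeta | 20.0 | 20.4 | 28.7 |
| eta | 4.00 | 9.5 | 2.1 |
| eta | 8.00 | 14.6 | 3.8 |
| eta | 12.0 | 22.1 | 9.2 |
| eta | 15.0 | 25.4 | 11.4 |
| eta | 20.0 | 29.3 | 15.1 |
| alpha | 2.00 | 2.7 | 0 |
| alpha | 5.00 | 7.9 | 0 |
| alpha | 10.0 | 14.2 | 1.1 |
| alpha | 15.0 | 20.4 | 1.0 |
| alpha | 20.0 | 26.7 | 3.3 |

(readings scatter by 1 percentage point)

- at the start none of the gas is in solution
- a reading or a percentage of single product counts all its forms, free or not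

- the flasks put in order of share of single product in all that became single product or double product or side product, best first, at 30 h (elm / maple / ash / oak)
- the share of single product in all that became single product or double product or side product of the flask you put first, at 30 h
- the share of single product in all that became single product or double product or side product of the flask you put last, at 30 h

I divided the first gain into the second, and time cancelled. From 10.0 h to 20.0 h alpha gave 0.150; this passing-on ratio, a differential selectivity, says how much of the new product became double product. Eta gave 0.450 from 12.0 h, and zeta gave 0.990 from 15.0 h. The ratio thus fell as the charge rose.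

Turned round, maple could pass ash if alpha's ratio reached zeta's. Alpha would then have gained 15 percentage points of double product; it gained 2.2 points, with a scatter of 1 point per reading. So I put the flasks in order of charge. For ash I reckoned 85.0% before side product, which no reading shows, above the forecast's figure.

The forecast gave ash > elm > oak > maple, with 78% and 27%, holding that “over-reaction is therefore worst in dilute flasks”.

The flasks gave ash > elm > oak > maple, with 78.9% and 27.3%.

    starting material + partner → single product + by-product (k = 0.0230 M⁻¹ s⁻¹)
    gas ⇌ partner, rate k2*(csat - [partner]) (kL = 5.40 × 10⁻⁴ s⁻¹)
    partner + single product → double product + by-product (k = 0.0600 M⁻¹ s⁻¹)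
    starting material + by-product → side product (k = 1.10 × 10⁻⁴ M⁻¹ s⁻¹)
    crystals ⇌ single product, rate k5*(cs5 - [single product]) while solid is left; crystals form when [single product] > cs5 (solubility = 0.950 mM, k = 0.00630 s⁻¹)

From 15.0 h to 30.0 h the passing-on ratio was 0.133 in ash and 1.12 in maple. At 30.0 h ash's partner went into single product 6.2 times as fast as into double product, while crystals held 34.8% of its charge, counted within its 38.0% of single product. The same flask read at 48.0 h had a ratio of 0.209 over the added stretch, and its share of single product stood at 74.1%.

The data were computed from invented constants, and the scatter is random.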